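**Retrosynthetic overview** (labdane numbering)
- Endgame: the acid comes from its methyl ester and the angelate is placed on an equatorial 2-OH. The 2-OH comes from a 2-ketone, and C-7=C-8 with C-17 comes from an 8-ketone through its kinetic enol triflate.
- Key disconnection: ring A is cut at C-1–C-10 and C-3–C-4, which removes an acetone unit (C-1, C-2, C-3) from between the two quaternary carbons. In the forward direction a bis-silyl acetone α,α′-dianion equivalent first captures a C-4 cation and then closes ring A at C-10 of a ring B enone.
- Enabling feature: in ring A the oxygenated C-2 lies midway between C-1 and C-3, which carry the quaternary C-10 and C-4. C-2 and C-8 are 1,5-related through C-1–C-10–C-9. H-5, H-9 and CH3-20 share one face (cis-fused rings A/B), which is what a tethered axial Michael attack followed by axial enolate protonation delivers.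
- Sources: ring B, C-4 with its two methyl groups and the C-5 stereocentre come from (+)-nopinone by cyclobutane cleavage. C-20 comes from cuprate addition/dehydrogenation. C-11 to C-16 (with C-13) come from the (R)-3-methylglutaric half ester by Negishi coupling.
- Order of rings: ring B (a carbocycle already present in nopinone) first, ring A second.

Key step: step 9

Assumption: read as written, the SMILES describes a cis-fused decalin, (2S,5R,9R,10S,13R). H-2, H-5, H-9 and CH3-20 lie on one face, O-2 and C-11 on the other, and the ester is the (Z)-2-methylbut-2-enoate (angelate); the route is designed for exactly this isomer.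

Step 1
Reactants: 1 methyl hydrogen (R)-3-methylglutarate
Product: 2 methyl (R)-5-hydroxy-3-methylpentanoate
Conditions: BH3·SMe2, THF, −10 to 0 °C; aq. NH4Cl; used crude
Reagents that add atoms: none
Why: Borane reduces the free carboxylic acid much faster than the methyl ester (chemoselective acid reduction), and the C-13 stereocentre, which comes from the starting material, is not touched.

Step 2
Reactants: 2 methyl (R)-5-hydroxy-3-methylpentanoate
Product: 3 methyl (S)-5-iodo-3-methylpentanoate
Conditions: I2, PPh3, imidazole, CH2Cl2, 0 °C
Reagents that add atoms: iodine, II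
Why: The Appel-type iodination replaces the primary hydroxyl by SN2 displacement of the alkoxyphosphonium ion under neutral conditions that outrun lactonisation and leave C-13 untouched (the descriptor changes only through priorities).

Step 3
Reactants: 4 1-(trimethylsilyl)propan-2-one
Product: 5 trimethyl{2-[(trimethylsilyl)oxy]prop-2-en-1-yl}silane
Conditions: LiN(i-Pr)2, THF, −78 °C; Me3SiCl
Reagents that add atoms: chlorotrimethylsilane, C[Si](C)(C)Cl
Why: Kinetic deprotonation of the α-silyl ketone by the hindered amide takes place at the unhindered methyl group, and O-silylation (silyl enol ether formation) gives a three-carbon unit whose two termini can react one after the other.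

Step 4
Reactants: 6 (1R,5S)-(+)-nopinone
Product: 7 (S)-4-(2-acetoxypropan-2-yl)cyclohex-1-en-1-yl acetate
Conditions: Ac2O, BF3·OEt2, Zn(OAc)2, 0 °C to rt
Reagents that add atoms: acetic anhydride, CC(=O)OC(C)=O
Why: Lewis-acid-promoted cyclobutane fragmentation breaks the bond between the α-bridgehead and the CMe2 carbon and traps both ends as acetates, so the untouched bridgehead becomes C-5 with retained configuration and the position of the enol double bond keeps the ring chiral.

Step 5
Reactants: 7 (S)-4-(2-acetoxypropan-2-yl)cyclohex-1-en-1-yl acetate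
Product: 8 2-[(1S)-4-oxocyclohex-2-en-1-yl]propan-2-yl acetate
Conditions: Pd(OAc)2 (5 mol %), Bu3SnOMe (20 mol %), allyl methyl carbonate, MeCN, 80 °C
Reagents that add atoms: none
Why: Palladium-catalysed dehydrogenation of the enol acetate through its tin enolate (Saegusa–Ito-type β-hydride elimination with allyl methyl carbonate as hydrogen acceptor) places the enone double bond regiospecifically on the side marked by the enol acetate, so C-5 stays a defined γ-stereocentre.

Step 6
Reactants: 8 2-[(1S)-4-oxocyclohex-2-en-1-yl]propan-2-yl acetate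
Product: 10 2-[(1S)-2-methyl-4-oxocyclohex-2-en-1-yl]propan-2-yl acetate, via lithium enolate 9 (not isolated)
Conditions: Me2CuLi (from CuI and MeLi), Et2O, −78 °C; then PhS(Cl)=N-t-Bu, THF, −78 °C
Reagents that add atoms: lithium dimethylcuprate, [Li+].C[Cu-]C
Why: Conjugate addition of the cuprate brings in C-20, and sulfenylation of the enolate with the sulfinimidoyl chloride followed by syn-elimination (one-pot β-alkylation–dehydrogenation of an enone) restores the enone and erases the transient C-10 stereocentre.

Step 7
Reactants: 10 2-[(1S)-2-methyl-4-oxocyclohex-2-en-1-yl]propan-2-yl acetate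
Product: 11 2-[(1S)-3-iodo-2-methyl-4-oxocyclohex-2-en-1-yl]propan-2-yl acetate
Conditions: I2, pyridine, CH2Cl2, rt
Reagents that add atoms: iodine, II
Why: α-Iodination of the enone by pyridine-mediated addition–iodination–elimination gives the 2-iodoenone without touching the γ-stereocentre or the tertiary acetate.

Step 8
Reactants: 11 2-[(1S)-3-iodo-2-methyl-4-oxocyclohex-2-en-1-yl]propan-2-yl acetate; 3 methyl (S)-5-iodo-3-methylpentanoate
Product: 13 methyl (3R)-5-[(3S)-3-(2-acetoxypropan-2-yl)-2-methyl-6-oxocyclohex-1-en-1-yl]-3-methylpentanoate, via alkylzinc iodide 12 (not isolated)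
Conditions: 3, Zn dust, LiCl, THF, 40 °C; then 11, Pd(dppf)Cl2 (5 mol %), THF/NMP, 50 °C
Reagents that add atoms: none
Why: Zinc insertion into the primary iodide and Negishi sp3–sp2 cross-coupling with the 2-iodoenone tolerate the ketone and both esters and join C-11 to C-9, bringing in C-13 with its configuration.

Step 9
Reactants: 13 methyl (3R)-5-[(3S)-3-(2-acetoxypropan-2-yl)-2-methyl-6-oxocyclohex-1-en-1-yl]-3-methylpentanoate; 5 trimethyl{2-[(trimethylsilyl)oxy]prop-2-en-1-yl}silane
Product: 15 methyl (5R,9S,10S,13R)-2,8-dioxo-17-norlabdan-15-oate, via silyl enol ether 14 (not isolated)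
Conditions: TiCl4 (4 equiv), 2,6-di-tert-butylpyridine, CH2Cl2, −78 °C, slow addition of 5 (1.5 equiv); −78 to −20 °C; aq. NaHCO3
Reagents that add atoms: none
Why: Proposed new method: TiCl4 ionises the tertiary acetate of 13 to the C-4 cation, which is captured at the CH2= terminus of 5 (C-3–C-4 bond) with loss of the allylic silyl group, so that the regiodefined silyl enol ether 14, nucleophilic only at C-1, is unveiled next to the TiCl4-bound enone and closes ring A by an intramolecular Mukaiyama–Michael addition to C-10. The closest known reaction types are the Lewis-acid tert-alkylation of silyl enol ethers and allylsilanes with tertiary halides or esters, the use of 2-siloxyallylsilanes as acetone α,α′-dianion equivalents, and intramolecular Mukaiyama–Michael additions to β,β-disubstituted cyclohexenones; what is new is their union in one flask on one substrate, which makes two C–C bonds and both quaternary carbons of ring A. Ring A closes in the 6-(enolendo)-exo-trig mode. C-10 is controlled by C-5, because the tethered C-1 can reach C-10 only on the face on which C-4 stands, antiparallel to the pseudoaxial H-5, so only the cis-fused decalin with H-5 and CH3-20 on one face can form; C-9 is set on quenching by axial protonation of the C-8 titanium enolate anti to the axial C-1, which also puts the side chain in its equatorial, thermodynamically preferred position. The step needs cation capture to beat proton loss (−78 °C, hindered pyridine as proton trap, excess 5; a hydride shift from C-5 is disfavoured because it would place the charge in conjugation with the carbonyl group), C-1 rather than C-3 as the second nucleophilic site (fixed by the position of the second silyl group, so the C-2 carbon is never a free ketone that C-20 could attack), and no intermolecular attack of 5 on the enone (the tetrasubstituted, hindered C-10 should react only intramolecularly).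

Step 10
Reactants: 15 methyl (5R,9S,10S,13R)-2,8-dioxo-17-norlabdan-15-oate
Product: 16 methyl (5R,9S,10S,13R)-2-oxo-8-(trifluoromethylsulfonyloxy)-17-norlabd-7-en-15-oate
Conditions: KN(SiMe3)2 (1.05 equiv), THF, −78 °C; N-(5-chloro-2-pyridyl)bis(trifluoromethanesulfonimide), −78 °C
Reagents that add atoms: N-(5-chloro-2-pyridyl)bis(trifluoromethanesulfonimide), FC(F)(F)S(=O)(=O)N(c1ccc(Cl)cn1)S(=O)(=O)C(F)(F)F
Why: Kinetic deprotonation by the bulky amide should occur at the accessible C-7 methylene rather than at C-9 or at the neopentyl C-1/C-3 methylenes shielded by the axial C-6, and O-triflation (enol triflate formation) fixes the C-7–C-8 double bond without touching C-9.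

Step 11
Reactants: 16 methyl (5R,9S,10S,13R)-2-oxo-8-(trifluoromethylsulfonyloxy)-17-norlabd-7-en-15-oate
Product: 17 methyl (5R,9R,10S,13R)-2-oxolabd-7-en-15-oate
Conditions: MeZnCl, Pd(PPh3)4 (5 mol %), THF, rt
Reagents that add atoms: methylzinc chloride, C[Zn]Cl
Why: Negishi methylation of the enol triflate installs C-17 on the preformed trisubstituted double bond under conditions that tolerate the ketone and the ester.

Step 12
Reactants: 17 methyl (5R,9R,10S,13R)-2-oxolabd-7-en-15-oate
Product: 18 methyl (2S,5R,9R,10S,13R)-2-hydroxylabd-7-en-15-oate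
Conditions: SmI2, H2O, THF, rt
Reagents that add atoms: none
Why: Single-electron (ketyl) reduction should give the thermodynamically favoured equatorial alcohol, since the samarium-bound oxygen avoids the two syn-axial methyl groups at C-4 and C-10 before the final protonation, and this sets C-2 as S while the alkene and ester stay inert.

Step 13
Reactants: 18 methyl (2S,5R,9R,10S,13R)-2-hydroxylabd-7-en-15-oate; 19 angelic acid
Product: 21 methyl (2S,5R,9R,10S,13R)-2-angeloyloxylabd-7-en-15-oate, via mixed anhydride 20 (not isolated)
Conditions: 19, 2,4,6-trichlorobenzoyl chloride, Et3N, toluene, rt; then 18, 80 °C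
Reagents that add atoms: none
Why: Yamaguchi-type esterification through the mixed anhydride without a nucleophilic catalyst acylates the unhindered equatorial alcohol with retention at C-2 and avoids Z-to-E isomerisation of the angelate.

Step 14
Reactants: 21 methyl (2S,5R,9R,10S,13R)-2-angeloyloxylabd-7-en-15-oate
Product: 22 (2S,5R,9R,10S,13R)-2-angeloyloxylabd-7-en-15-oic acid
Conditions: LiOH, THF/H2O, 0 °C to rt; then dil. HCl
Reagents that add atoms: lithium hydroxide, [Li+].[OH-]
Why: Saponification should distinguish the unhindered methyl ester from the conjugated, α-branched ester of a secondary alcohol, so that mild hydroxide cleaves only the former.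

**Compound list**
1 | methyl hydrogen (R)-3-methylglutarate | OC(=O)C[C@@H](C)CC(=O)OC | starting material
2 | methyl (R)-5-hydroxy-3-methylpentanoate | OCC[C@@H](C)CC(=O)OC | intermediate
3 | methyl (S)-5-iodo-3-methylpentanoate | ICC[C@@H](C)CC(=O)OC | intermediate
4 | 1-(trimethylsilyl)propan-2-one | CC(=O)C[Si](C)(C)C | starting material
5 | trimethyl{2-[(trimethylsilyl)oxy]prop-2-en-1-yl}silane | C=C(C[Si](C)(C)C)O[Si](C)(C)C | intermediate
6 | (1R,5S)-(+)-nopinone (6,6-dimethylbicyclo[3.1.1]heptan-2-one) | O=C1CC[C@H]2C[C@@H]1C2(C)C | starting material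
7 | (S)-4-(2-acetoxypropan-2-yl)cyclohex-1-en-1-yl acetate | CC(=O)OC(C)(C)[C@H]1CCC(OC(C)=O)=CC1 | intermediate
8 | 2-[(1S)-4-oxocyclohex-2-en-1-yl]propan-2-yl acetate | CC(=O)OC(C)(C)[C@H]1CCC(=O)C=C1 | intermediate
9 | lithium (3S,4S)-4-(2-acetoxypropan-2-yl)-3-methylcyclohex-1-en-1-olate (methyl trans to the side group) | CC(=O)OC(C)(C)[C@H]1CCC([O-])=C[C@@H]1C.[Li+] | intermediate
10 | 2-[(1S)-2-methyl-4-oxocyclohex-2-en-1-yl]propan-2-yl acetate | CC(=O)OC(C)(C)[C@H]1CCC(=O)C=C1C | intermediate
11 | 2-[(1S)-3-iodo-2-methyl-4-oxocyclohex-2-en-1-yl]propan-2-yl acetate | CC(=O)OC(C)(C)[C@H]1CCC(=O)C(I)=C1C | intermediate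
12 | [(3S)-5-methoxy-3-methyl-5-oxopentyl]zinc iodide | I[Zn]CC[C@@H](C)CC(=O)OC | intermediate
13 | methyl (3R)-5-[(3S)-3-(2-acetoxypropan-2-yl)-2-methyl-6-oxocyclohex-1-en-1-yl]-3-methylpentanoate | CC(=O)OC(C)(C)[C@H]1CCC(=O)C(CC[C@@H](C)CC(=O)OC)=C1C | intermediate
14 | methyl (3R)-3-methyl-5-[(3R)-2-methyl-3-{2-methyl-4-[(trimethylsilyl)oxy]pent-4-en-2-yl}-6-oxocyclohex-1-en-1-yl]pentanoate | C=C(O[Si](C)(C)C)CC(C)(C)[C@H]1CCC(=O)C(CC[C@@H](C)CC(=O)OC)=C1C | intermediate
15 | methyl (5R,9S,10S,13R)-2,8-dioxo-17-norlabdan-15-oate (cis-fused; H-5, H-9, CH3-20 on one face) | O=C1CC(C)(C)[C@H]2CCC(=O)[C@@H](CC[C@@H](C)CC(=O)OC)[C@@]2(C)C1 | intermediate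
16 | methyl (5R,9S,10S,13R)-2-oxo-8-(trifluoromethylsulfonyloxy)-17-norlabd-7-en-15-oate | O=C1CC(C)(C)[C@H]2CC=C(OS(=O)(=O)C(F)(F)F)[C@@H](CC[C@@H](C)CC(=O)OC)[C@@]2(C)C1 | intermediate
17 | methyl (5R,9R,10S,13R)-2-oxolabd-7-en-15-oate | O=C1CC(C)(C)[C@H]2CC=C(C)[C@@H](CC[C@@H](C)CC(=O)OC)[C@@]2(C)C1 | intermediate
18 | methyl (2S,5R,9R,10S,13R)-2-hydroxylabd-7-en-15-oate (equatorial OH) | O[C@H]1CC(C)(C)[C@H]2CC=C(C)[C@@H](CC[C@@H](C)CC(=O)OC)[C@@]2(C)C1 | intermediate
19 | angelic acid, (Z)-2-methylbut-2-enoic acid | C/C=C(/C)C(=O)O | starting material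
20 | (Z)-2-methylbut-2-enoic 2,4,6-trichlorobenzoic anhydride | C/C=C(/C)C(=O)OC(=O)c1c(Cl)cc(Cl)cc1Cl | intermediate
21 | methyl (2S,5R,9R,10S,13R)-2-angeloyloxylabd-7-en-15-oate | C/C=C(/C)C(=O)O[C@H]1CC(C)(C)[C@H]2CC=C(C)[C@@H](CC[C@@H](C)CC(=O)OC)[C@@]2(C)C1 | intermediate
22 | (2S,5R,9R,10S,13R)-2-angeloyloxylabd-7-en-15-oic acid | C/C=C(/C)C(=O)O[C@H]1CC(C)(C)[C@H]2CC=C(C)[C@@H](CC[C@@H](C)CC(=O)O)[C@@]2(C)C1 | target

**Step count**
Total steps: 14. Longest linear sequence: 11 (steps 4 to 14, from 6).

**Steps most likely to fail**

Step 9 (proposed method). The tertiary cation may lose a proton, and the resulting isopropylidene dienone would aromatise. Alternatively the silyl nucleophile may be protodesilylated before the hindered ring closure takes place.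
The fallback uses known chemistry and sets out from 13. Lewis-acid tert-alkylation of isopropenyloxytrimethylsilane (TiCl4, CH2Cl2, −78 °C) gives the isolable methyl ketone methyl (3R)-3-methyl-5-[(3R)-2-methyl-3-(2-methyl-4-oxopentan-2-yl)-6-oxocyclohex-1-en-1-yl]pentanoate F1. Its less substituted pyrrolidine enamine, formed at the methyl side, is then heated in toluene. This closes ring A by an intramolecular Stork enamine Michael addition, and hydrolysis returns to 15.

Step 10. Site selectivity between the two ketones may be poor, with competing enolisation at C-1 or C-3.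
The fallback sets out from 15 and relies on nucleophilic addition instead of enolisation. MeMgBr/CeCl3 (1 equiv, THF, −78 °C) should add only to the more accessible C-8 carbonyl from its equatorial side. This gives methyl (5R,10S,13R)-8-hydroxy-2-oxolabdan-15-oate (axial 8-OH on the face of C-11) F2. syn-Dehydration with methyl N-(triethylammoniosulfonyl)carbamate in benzene at 50 °C removes a C-7 hydrogen and comes back to the route at 17.

Step 12. Electron transfer to the hindered ketone may be slow, or the facial outcome may be mixed.
The fallback sets out from 17. LiBH(s-Bu)3 (THF, −78 °C) attacks from the open equatorial side and gives the axial alcohol methyl (2R,5R,9R,10S,13R)-2-hydroxylabd-7-en-15-oate F3. A Mitsunobu reaction with 19 (PPh3, diisopropyl azodicarboxylate, toluene, 0 °C) then inverts C-2 while forming the ester. It rejoins the route at 21.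

**Further compounds**
F1 | step 9 | methyl (3R)-3-methyl-5-[(3R)-2-methyl-3-(2-methyl-4-oxopentan-2-yl)-6-oxocyclohex-1-en-1-yl]pentanoate | CC(=O)CC(C)(C)[C@H]1CCC(=O)C(CC[C@@H](C)CC(=O)OC)=C1C
F2 | step 10 | methyl (5R,10S,13R)-8-hydroxy-2-oxolabdan-15-oate (axial 8-OH on the face of C-11) | O=C1CC(C)(C)[C@H]2CC[C@@](C)(O)[C@@H](CC[C@@H](C)CC(=O)OC)[C@@]2(C)C1
F3 | step 12 | methyl (2R,5R,9R,10S,13R)-2-hydroxylabd-7-en-15-oate | O[C@@H]1CC(C)(C)[C@H]2CC=C(C)[C@@H](CC[C@@H](C)CC(=O)OC)[C@@]2(C)C1
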